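**Retrosynthetic overview**
- The last bond made is O1–C2 of ring C: the target comes from a 2'-hydroxychalcone by a catalyst-controlled 6-endo oxa-Michael closure that sets C2 as S.
- The chalcone comes from a Claisen–Schmidt union of 2',4'-dihydroxyacetophenone with a trans-diol chroman aldehyde.
- The trans-diol comes from two C–O bond formations on a 2,2-dimethyl-2H-chromene: salen-manganese epoxidation (sets C3), then water opening at C4 with inversion.
- The chromene comes from an aryl 1,1-dimethylpropargyl ether (Claisen cascade), made from 3,4-dihydroxybenzaldehyde and 3-chloro-3-methylbut-1-yne.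
- Ring order: both benzene rings are bought, the dimethylpyran ring is closed first, the pyranone ring C last.

Assumption: the SMILES is read as the (2S)-flavanone whose dimethylchroman unit carries a trans-(3R,4S)-3,4-diol and an 8-OH; all descriptors below follow this reading.

**Route**

Step 1
Reactants: 1 3,4-dihydroxybenzaldehyde; 2 3-chloro-3-methylbut-1-yne
Product: 4 5-formyl-2-[(2-methylbut-3-yn-2-yl)oxy]phenyl acetate, via propargyl ether phenol 3 (not isolated)
Conditions: 2 (1.2 equiv), K2CO3 (1.1 equiv), KI (10 mol%), CuCl (2 mol%), DMF, N2, 45 °C, 12 h; then Ac2O (1.5 equiv), K2CO3 (1.5 equiv), 0 °C to rt, 1 h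
Reagents that add atoms: acetic anhydride, CC(=O)OC(C)=O
Why: The 4-OH, para to the formyl group and much the more acidic, is ionised selectively by one equivalent of carbonate and etherified by the copper acetylide electrophile formed from 2 (Cu-catalysed propargylic Williamson-type O-alkylation), after which acetic anhydride caps the remaining 3-OH in the same pot so that no free phenol meets the later oxidant.

Step 2
Reactants: 4 5-formyl-2-[(2-methylbut-3-yn-2-yl)oxy]phenyl acetate
Product: 5 6-formyl-2,2-dimethyl-2H-chromen-8-yl acetate
Conditions: o-dichlorobenzene, 175 °C, 3 h, N2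
Reagents that add atoms: none
Why: Aryl propargyl Claisen rearrangement to the only free ortho carbon, then enolisation, 1,5-hydrogen shift and oxa-6π-electrocyclisation, closes the 2,2-dimethyl-2H-pyran ring, while the aryl acetate and the aldehyde are thermally inert.

Step 3
Reactants: 5 6-formyl-2,2-dimethyl-2H-chromen-8-yl acetate
Product: 7 (3R,4S)-6-formyl-3,4-dihydroxy-2,2-dimethylchroman-8-yl acetate, via (3R,4R)-epoxide 6 (not isolated)
Conditions: (R,R)-[N,N'-bis(3,5-di-tert-butylsalicylidene)cyclohexane-1,2-diaminato]MnCl (C36H52ClMnN2O2, trivalent manganese, 4 mol%), mCPBA (2 equiv), N-methylmorpholine N-oxide (5 equiv), CH2Cl2, −78 °C, 1 h; aqueous NaHCO3 wash, solvent switch; then 0.05 M HClO4, THF/H2O 3:1, 0 °C to rt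
Reagents that add atoms: 3-chloroperoxybenzoic acid (mCPBA), OOC(=O)c1cccc(Cl)c1; water, O
Why: Jacobsen–Katsuki epoxidation by the (R,R)-salen oxo-manganese species gives the (3R,4R)-epoxide of this electron-poor cis-olefin (the same sense as for 6-cyano-2,2-dimethylchromene), and acid-catalysed hydrolysis then delivers water to benzylic C4 with inversion while the neopentyl C3–O bond is untouched, so C3 is R (oxygen from the peracid) and C4 is S (oxygen from water) in a trans-diol.

Step 4
Reactants: 7 (3R,4S)-6-formyl-3,4-dihydroxy-2,2-dimethylchroman-8-yl acetate; 8 1-(2,4-dihydroxyphenyl)ethanone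
Product: 10 (E)-1-(2,4-dihydroxyphenyl)-3-[(3R,4S)-3,4,8-trihydroxy-2,2-dimethylchroman-6-yl]prop-2-en-1-one, via deacetylated aldehyde 9 (not isolated)
Conditions: KOH (50% aq, 12 equiv), EtOH, argon, 0 °C to rt, 48 h; then cold 1 M HCl to pH 4
Reagents that add atoms: none
Why: Claisen–Schmidt aldol condensation in which hydroxide first removes the aryl acetate, the resulting phenoxide sits meta to the formyl group and does not deactivate it, and the acetophenone enolate adds and dehydrates by E1cB to the (E)-enone, while the trans-diol has no acidic C–H and no quinone-methide pathway and keeps its configuration.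

Step 5
Reactants: 10 (E)-1-(2,4-dihydroxyphenyl)-3-[(3R,4S)-3,4,8-trihydroxy-2,2-dimethylchroman-6-yl]prop-2-en-1-one
Product: 11 (2S)-7-hydroxy-2-[(3R,4S)-3,4,8-trihydroxy-2,2-dimethylchroman-6-yl]chroman-4-one
Conditions: (S)-(6-methoxyquinolin-4-yl)[(1S,2S,4S,5R)-5-vinylquinuclidin-2-yl]methanamine (9-amino-9-deoxy-epi-quinine, C20H25N3O, 20 mol%), PhCO2H (40 mol%), THF, 25 °C, 48 h, dark, argon
Reagents that add atoms: none
Why: Proposed new method: enantioselective 6-endo oxa-Michael closure of an unactivated, unprotected 2'-hydroxychalcone under primary-amine iminium catalysis, in which the catalyst NH2 condenses with the ketone (o-hydroxyaryl ketones form ketimines readily because an O–H···N hydrogen bond replaces the deactivating O–H···O=C one), the protonated ketiminium makes C-β electrophilic enough for the neutral 2'-OH, that OH turns towards the s-trans enimine and is deprotonated in the transition state by the quinuclidine/benzoate pair held on one side of the ion pair so that oxygen adds to the C-β face left open by the quinoline wall (taken to be the face leading to 2S), and the resulting 4-aminochromene enamine is protonated at C3 and hydrolysed to release 11 and the amine; the product has no ortho-OH and re-condenses far more slowly, and the buffered medium is too weakly basic for E1cB ring opening, so the closure is under kinetic control and the remote diol is a bystander; the closest known reaction types are cinchona primary-amine iminium-catalysed hetero-Michael additions to enones (intramolecular aza-Michael additions of carbamates, additions of oximes and hydroperoxides) and the racemic amine-mediated Kabbe-type closure of 2'-hydroxychalcones.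

**Compound list**

1 | 3,4-dihydroxybenzaldehyde | O=Cc1ccc(O)c(O)c1 | starting material
2 | 3-chloro-3-methylbut-1-yne | CC(C)(Cl)C#C | starting material
3 | 3-hydroxy-4-[(2-methylbut-3-yn-2-yl)oxy]benzaldehyde | O=Cc1ccc(OC(C)(C)C#C)c(O)c1 | intermediate
4 | 5-formyl-2-[(2-methylbut-3-yn-2-yl)oxy]phenyl acetate | CC(=O)Oc1cc(C=O)ccc1OC(C)(C)C#C | intermediate
5 | 6-formyl-2,2-dimethyl-2H-chromen-8-yl acetate | CC(=O)Oc1cc(C=O)cc2C=CC(C)(C)Oc12 | intermediate
6 | (3R,4R)-3,4-epoxy-6-formyl-2,2-dimethylchroman-8-yl acetate | CC1(C)Oc2c(OC(C)=O)cc(C=O)cc2[C@H]3O[C@@H]13 | intermediate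
7 | (3R,4S)-6-formyl-3,4-dihydroxy-2,2-dimethylchroman-8-yl acetate | CC1(C)Oc2c(OC(C)=O)cc(C=O)cc2[C@H](O)[C@H]1O | intermediate
8 | 1-(2,4-dihydroxyphenyl)ethanone (2',4'-dihydroxyacetophenone) | CC(=O)c1ccc(O)cc1O | starting material
9 | (3R,4S)-3,4,8-trihydroxy-2,2-dimethylchroman-6-carbaldehyde | CC1(C)Oc2c(O)cc(C=O)cc2[C@H](O)[C@H]1O | intermediate
10 | (E)-1-(2,4-dihydroxyphenyl)-3-[(3R,4S)-3,4,8-trihydroxy-2,2-dimethylchroman-6-yl]prop-2-en-1-one | CC1(C)Oc2c(O)cc(/C=C/C(=O)c3ccc(O)cc3O)cc2[C@H](O)[C@H]1O | intermediate
11 | (2S)-7-hydroxy-2-[(3R,4S)-3,4,8-trihydroxy-2,2-dimethylchroman-6-yl]chroman-4-one | CC1(C)Oc2c(O)cc([C@@H]3CC(=O)c4ccc(O)cc4O3)cc2[C@H](O)[C@H]1O | target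

**Step count and risks**

Total steps: 5. Longest linear sequence: 5 (1 → 4 → 5 → 7 → 10 → 11); 8 enters at step 4.

The three steps most likely to fail:

Step 5 (the proposed new closure). The ketimine may be a resting state, the catalyst may be tied up as its aza-Michael adduct, and the selectivity and its sense are unproven. The 2S configuration must be confirmed on the first run by circular dichroism (positive Cotton effect near 330 nm, negative near 290 nm) and by HPLC against the epimer. If the sense is opposite, the pseudo-enantiomeric quinidine-derived amine (C20H25N3O) is used. Conversion is limited by the chalcone–flavanone equilibrium, so unreacted 10 is recovered. The fallback with known chemistry sets out from 10. Heating 10 with NaOAc in EtOH/H2O at reflux gives the equilibrium mixture of 11 and its C2 epimer (2R)-7-hydroxy-2-[(3R,4S)-3,4,8-trihydroxy-2,2-dimethylchroman-6-yl]chroman-4-one F1, with some 10 left. The two epimers are separated by preparative HPLC on an amylose tris(3,5-dimethylphenylcarbamate) phase. F1 is returned to the NaOAc conditions, where it opens to 10 and closes again, so material is recycled. The fallback comes back to the route at 11.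

Step 4 (Claisen–Schmidt without protecting groups). The doubly ionised acetophenone is a weak nucleophile, and Cannizzaro reaction or air oxidation may take over. The fallback replaces the aldol by a Wittig olefination under neutral conditions and sets out from 7. Commercial 2-chloro-1-(2,4-dihydroxyphenyl)ethanone and PPh3 (MeCN, 60 °C) give [2-(2,4-dihydroxyphenyl)-2-oxoethyl]triphenylphosphonium chloride F2. Aqueous Na2CO3 converts it into the stabilised ylide 1-(2,4-dihydroxyphenyl)-2-(triphenylphosphoranylidene)ethanone F3. Heating F3 with 7 in THF at 65 °C gives the (E)-enone (3R,4S)-6-[(E)-3-(2,4-dihydroxyphenyl)-3-oxoprop-1-enyl]-3,4-dihydroxy-2,2-dimethylchroman-8-yl acetate F4. Brief treatment with catalytic K2CO3 in MeOH at 0 °C removes the aryl acetate, and the fallback comes back to the route at 10.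

Step 3 (epoxidation and hydrolysis). Ionisation at C4 during the acid hydrolysis would give some cis-diol, and the selectivity with the 8-acetoxy-6-formyl substitution may be below that of the 6-cyano model. The fallback abandons solvolysis and sets out from 6, isolated by filtration through triethylamine-deactivated silica. Tetrabutylammonium benzoate and benzoic acid (1.5 equiv each, MeCN, 50 °C) open the epoxide by SN2 attack at C4 without a cation, giving (3R,4S)-8-acetoxy-6-formyl-3-hydroxy-2,2-dimethylchroman-4-yl benzoate F5, which can be recrystallised to raise the enantiomeric purity. F5 is put directly into the step 4 conditions, where KOH removes the benzoate and the acetate. The fallback comes back to the route at 9, formed in the flask, and from there goes on to 10.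

**Further compounds**

F1 | step 5 | (2R)-7-hydroxy-2-[(3R,4S)-3,4,8-trihydroxy-2,2-dimethylchroman-6-yl]chroman-4-one | CC1(C)Oc2c(O)cc([C@H]3CC(=O)c4ccc(O)cc4O3)cc2[C@H](O)[C@H]1O
F2 | step 4 | [2-(2,4-dihydroxyphenyl)-2-oxoethyl]triphenylphosphonium chloride | [Cl-].O=C(C[P+](c1ccccc1)(c1ccccc1)c1ccccc1)c1ccc(O)cc1O
F3 | step 4 | 1-(2,4-dihydroxyphenyl)-2-(triphenylphosphoranylidene)ethanone | O=C(C=P(c1ccccc1)(c1ccccc1)c1ccccc1)c1ccc(O)cc1O
F4 | step 4 | (3R,4S)-6-[(E)-3-(2,4-dihydroxyphenyl)-3-oxoprop-1-enyl]-3,4-dihydroxy-2,2-dimethylchroman-8-yl acetate | CC1(C)Oc2c(OC(C)=O)cc(/C=C/C(=O)c3ccc(O)cc3O)cc2[C@H](O)[C@H]1O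
F5 | step 3 | (3R,4S)-8-acetoxy-6-formyl-3-hydroxy-2,2-dimethylchroman-4-yl benzoate | CC1(C)Oc2c(OC(C)=O)cc(C=O)cc2[C@H](OC(=O)c3ccccc3)[C@H]1O
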